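**Retrosynthetic overview**
1. 30 ⇐ 29 ⇐ 27 ⇐ 26. The last steps only unmask C3–OH and C11=C13 and esterify C6 with inversion.
2. Key disconnection: C4–C15 and C5–C6 are made in one nickel-catalysed event, 26 ⇐ monocyclic ynal 23 + acyloxymethylzinc iodide 4. This closes the ten-membered ring C1–C10, fixes the C4=C5 geometry, creates C6 and brings in the C15 ester intact.
3. Enabling feature: on the C4=C5 bond of the ten-membered ring, C15 and C6 are cis (ring-E), C5 carries only H and C6 carries O. The array O–C6–C5H=C4–C15 is therefore the retron of a syn addition of an aldehyde carbon and an alkyl group across the terminal alkyne C4≡C5–H.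
4. 23 ⇐ butenolide 17 (radical formyl equivalent at C7; Mannich base at C11 as masked C11=C13) ⇐ aldehyde 13 (organocatalytic C8–O, Z-olefination) ⇐ alkyne 5 (carboalumination for E-C1=C10, asymmetric alkynylation for C3).
5. Ring order: γ-lactone first (step 11), ten-membered carbocycle second (step 16).

Key step: step 16

Remark: positions are named by germacrane numbering (ring C1–C10; C11–C13 on the lactone side; C14 = methyl on C10; C15 = oxymethyl carbon on C4).

**Route**

Step 1
Reactants: 1 3-methylbutanoyl chloride (isovaleryl chloride)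
Product: 2 chloromethyl 3-methylbutanoate
Conditions: (CH2O)n, ZnCl2 (cat.), neat, 0 to 60 °C
Reagents that add atoms: paraformaldehyde (as formaldehyde), C=O
Why: Lewis-acid-catalysed insertion of formaldehyde into the acyl chloride C–Cl bond is the classical α-chloroalkyl ester synthesis and needs no further reagent.

Step 2
Reactants: 2 chloromethyl 3-methylbutanoate
Product: 3 iodomethyl 3-methylbutanoate
Conditions: NaI, acetone, rt, dark
Reagents that add atoms: sodium iodide, [Na+].[I-]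
Why: Finkelstein halide exchange at an activated primary carbon, driven by precipitation of the chloride salt.

Step 3
Reactants: 3 iodomethyl 3-methylbutanoate
Product: 4 [(3-methylbutanoyloxy)methyl]zinc iodide (titrated THF solution)
Conditions: activated Zn dust, THF, 10 to 15 °C
Reagents that add atoms: zinc, [Zn]
Why: Direct zinc insertion into α-acyloxyalkyl iodides is a known route to functionalised organozinc halides, the ester carbonyl chelating zinc and keeping the reagent from carbenoid decay.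

Step 4
Reactants: 5 tert-butyldimethyl(pent-4-yn-1-yloxy)silane
Product: 8 (3E)-7-(tert-butyldimethylsilyloxy)-4-methylhept-3-en-1-ol, via alkenyldimethylalane 6 (not isolated), via lithium alanate 7 (not isolated)
Conditions: Me3Al, Cp2ZrCl2 (cat.), CH2Cl2, 0 °C to rt; evaporate; n-BuLi, hexane–THF, −78 °C; oxirane, −78 °C to rt; aq. work-up
Reagents that add atoms: trimethylaluminium, C[Al](C)C; oxirane, C1CO1
Why: Negishi zirconium-catalysed syn-carboalumination puts CH3 on the internal and Al on the terminal alkyne carbon (E-C1=C10), and the derived alanate opens oxirane with retention of the alkene geometry.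

Step 5
Reactants: 8 (3E)-7-(tert-butyldimethylsilyloxy)-4-methylhept-3-en-1-ol
Product: 9 (3E)-7-(tert-butyldimethylsilyloxy)-4-methylhept-3-enal
Conditions: Dess–Martin periodinane, pyridine, CH2Cl2, 0 °C; used crude
Reagents that add atoms: none
Why: Buffered Dess–Martin oxidation is mild enough to give the β,γ-unsaturated aldehyde without moving the double bond into conjugation.

Step 6
Reactants: 9 (3E)-7-(tert-butyldimethylsilyloxy)-4-methylhept-3-enal
Product: 10 (3R,5E)-9-(tert-butyldimethylsilyloxy)-6-methyl-1-(trimethylsilyl)non-5-en-1-yn-3-ol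
Conditions: Me3SiC≡CH, Et2Zn, toluene, reflux; then (S)-BINOL (cat.), Ti(Oi-Pr)4 (cat.), Et2O, 9, rt
Reagents that add atoms: (trimethylsilyl)acetylene, C#C[Si](C)(C)C
Why: Catalytic asymmetric alkynylzinc addition (BINOL–titanium type) works without amine base and should deliver the alkynyl group to the Si face of the aldehyde, setting C3 as R.

Step 7
Reactants: 10 (3R,5E)-9-(tert-butyldimethylsilyloxy)-6-methyl-1-(trimethylsilyl)non-5-en-1-yn-3-ol
Product: 11 (3R,5E)-3,9-bis(tert-butyldimethylsilyloxy)-6-methyl-1-(trimethylsilyl)non-5-en-1-yne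
Conditions: TBSCl, imidazole, DMF, rt
Reagents that add atoms: tert-butyldimethylsilyl chloride, CC(C)(C)[Si](C)(C)Cl
Why: Imidazole-promoted silylation of a secondary alcohol does not touch the stereocentre.

Step 8
Reactants: 11 (3R,5E)-3,9-bis(tert-butyldimethylsilyloxy)-6-methyl-1-(trimethylsilyl)non-5-en-1-yne
Product: 12 (4E,7R)-7-(tert-butyldimethylsilyloxy)-4-methyl-9-(trimethylsilyl)non-4-en-8-yn-1-ol
Conditions: camphorsulfonic acid (cat.), MeOH–CH2Cl2, 0 °C
Reagents that add atoms: none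
Why: Acid-catalysed methanolysis discriminates sterically, so the primary silyl ether is cleaved well before the secondary propargylic one, and the alkynyl C–Si bond is inert to acid.

Step 9
Reactants: 12 (4E,7R)-7-(tert-butyldimethylsilyloxy)-4-methyl-9-(trimethylsilyl)non-4-en-8-yn-1-ol
Product: 13 (4E,7R)-7-(tert-butyldimethylsilyloxy)-4-methyl-9-(trimethylsilyl)non-4-en-8-ynal
Conditions: Dess–Martin periodinane, pyridine, CH2Cl2, 0 °C to rt
Reagents that add atoms: none
Why: Dess–Martin oxidation of a primary alcohol stops at the aldehyde and tolerates silyl ethers, the alkene and the silylalkyne.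

Step 10
Reactants: 13 (4E,7R)-7-(tert-butyldimethylsilyloxy)-4-methyl-9-(trimethylsilyl)non-4-en-8-ynal
Product: 15 ethyl (2Z,4S,6E,9R)-4-(anilinooxy)-9-(tert-butyldimethylsilyloxy)-6-methyl-11-(trimethylsilyl)undeca-2,6-dien-10-ynoate, via α-aminoxy aldehyde 14 (not isolated)
Conditions: PhNO, D-proline (cat.), MeCN, −20 °C; then (PhO)2P(O)CH2CO2Et/NaH, THF, −78 °C
Reagents that add atoms: nitrosobenzene, O=Nc1ccccc1; ethyl (diphenoxyphosphoryl)acetate, CCOC(=O)CP(=O)(Oc1ccccc1)Oc1ccccc1
Why: Proline-enamine α-aminoxylation (D-proline gives the 2S aldehyde and thereby sets C8 under catalyst control) is followed in the same flask by a Z-selective Horner–Wadsworth–Emmons reaction with the diaryl (Ando-type) phosphonate.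

Step 11
Reactants: 15 ethyl (2Z,4S,6E,9R)-4-(anilinooxy)-9-(tert-butyldimethylsilyloxy)-6-methyl-11-(trimethylsilyl)undeca-2,6-dien-10-ynoate
Product: 17 (5S)-5-[(2E,5R)-5-(tert-butyldimethylsilyloxy)-2-methyl-7-(trimethylsilyl)hept-2-en-6-yn-1-yl]furan-2(5H)-one, via γ-hydroxy enoate 16 (not isolated)
Conditions: Cu(OAc)2·H2O (cat.), EtOH, rt
Reagents that add atoms: none
Why: Copper(II)-catalysed N–O cleavage frees the C8 hydroxyl, which lactonises spontaneously onto the cis ester (known aminoxylation/cis-olefination route to γ-butenolides) without touching C8.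

Step 12
Reactants: 17 (5S)-5-[(2E,5R)-5-(tert-butyldimethylsilyloxy)-2-methyl-7-(trimethylsilyl)hept-2-en-6-yn-1-yl]furan-2(5H)-one
Product: 18 (4R,5S)-4-(1,3-dioxolan-2-yl)-5-[(2E,5R)-5-(tert-butyldimethylsilyloxy)-2-methyl-7-(trimethylsilyl)hept-2-en-6-yn-1-yl]oxolan-2-one (4,5-trans)
Conditions: (n-Bu4N)4W10O32 (cat.), 1,3-dioxolane–MeCN, 390 nm LED, rt
Reagents that add atoms: 1,3-dioxolane, C1COCO1
Why: Decatungstate hydrogen-atom transfer makes the nucleophilic 1,3-dioxolan-2-yl radical, which reacts only with the electron-poor butenolide (Giese addition) at the β-carbon anti to the C8 side chain, setting C7 trans to C8.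

Step 13
Reactants: 18 (4R,5S)-4-(1,3-dioxolan-2-yl)-5-[(2E,5R)-5-(tert-butyldimethylsilyloxy)-2-methyl-7-(trimethylsilyl)hept-2-en-6-yn-1-yl]oxolan-2-one
Product: 20 (3S,4R,5S)-3-[(dimethylamino)methyl]-4-(1,3-dioxolan-2-yl)-5-[(2E,5R)-5-(tert-butyldimethylsilyloxy)-2-methyl-7-(trimethylsilyl)hept-2-en-6-yn-1-yl]oxolan-2-one, via lithium enolate 19 (not isolated)
Conditions: LDA, THF, −78 °C; CH2=NMe2+ I−, −78 to 0 °C
Reagents that add atoms: Eschenmoser's salt, C=[N+](C)C.[I-]
Why: Mannich reaction of the lactone enolate with Eschenmoser's salt takes place anti to the C7 substituent (C11 is destroyed again in step 18) and installs C13 as an amine that keeps the acrylate unit hidden from nickel(0).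

Step 14
Reactants: 20 (3S,4R,5S)-3-[(dimethylamino)methyl]-4-(1,3-dioxolan-2-yl)-5-[(2E,5R)-5-(tert-butyldimethylsilyloxy)-2-methyl-7-(trimethylsilyl)hept-2-en-6-yn-1-yl]oxolan-2-one
Product: 21 (3S,4R,5S)-3-[(dimethylamino)methyl]-4-(1,3-dioxolan-2-yl)-5-[(2E,5R)-5-(tert-butyldimethylsilyloxy)-2-methylhept-2-en-6-yn-1-yl]oxolan-2-one
Conditions: AgNO3 (cat.), acetone–H2O, rt
Reagents that add atoms: none
Why: Silver(I)-catalysed protiodesilylation is specific for alkynyl–SiMe3 and, being neutral, spares the silyl ether, the lactone and the β-amino carbonyl unit.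

Step 15
Reactants: 21 (3S,4R,5S)-3-[(dimethylamino)methyl]-4-(1,3-dioxolan-2-yl)-5-[(2E,5R)-5-(tert-butyldimethylsilyloxy)-2-methylhept-2-en-6-yn-1-yl]oxolan-2-one
Product: 23 (2S,3R,4S)-2-[(2E,5R)-5-(tert-butyldimethylsilyloxy)-2-methylhept-2-en-6-yn-1-yl]-4-[(dimethylamino)methyl]-5-oxooxolane-3-carbaldehyde, via lutidinium mixed acetal 22 (not isolated)
Conditions: TESOTf, 2,6-lutidine, CH2Cl2, 0 °C; then H2O; used at once
Reagents that add atoms: water, O
Why: Silyl triflate/lutidine activation of an aldehyde acetal followed by hydrolysis is a weakly basic acetal cleavage that leaves TBS ethers and lactones alone, and C7 cannot be scrambled because the trans arrangement is also the thermodynamic one.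

Step 16
Reactants: 23 (2S,3R,4S)-2-[(2E,5R)-5-(tert-butyldimethylsilyloxy)-2-methylhept-2-en-6-yn-1-yl]-4-[(dimethylamino)methyl]-5-oxooxolane-3-carbaldehyde; 4 [(3-methylbutanoyloxy)methyl]zinc iodide
Product: 26 (3R,6S,7S,8S,11S)-3-(tert-butyldimethylsilyloxy)-13-(dimethylamino)-6-hydroxy-15-(3-methylbutanoyloxy)germacra-1(10)E,4E-dien-12,8-olide, via oxanickelacycle 24 (not isolated), via zinc alkoxide 25 (not isolated)
Conditions: Ni(cod)2 (20 mol %), IMes·HCl (20 mol %), KOt-Bu (20 mol %), 4 (3 equiv), THF, 0 °C to rt, 23 added by syringe pump over 10 h (final 2 mM); pH 7 buffer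
Reagents that add atoms: none
Why: Proposed new method: Ni(0) binds the terminal alkyne and the aldehyde of 23, oxidative cyclisation forms C5–C6 and oxanickelacyclopentene 24 (Ni on C4, O6 on Ni), the oxophilic zinc of 4 takes the alkoxide while its acyloxymethyl group moves to nickel, and reductive elimination forges C4–C15 to give zinc alkoxide 25 and Ni(0). The closest known reactions are the nickel-catalysed alkylative cyclisation of ynals, the three-component aldehyde/terminal-alkyne/organozinc coupling (alkyl to the internal, carbonyl carbon to the terminal alkyne carbon) and the Ni–NHC endo-selective reductive macrocyclisation of terminal-alkyne ynals; new here are the ten-membered ring size and a chelate-stabilised acyloxymethylzinc as alkyl donor. The ten-membered carbocycle is closed in the endo mode at the terminal alkyne carbon, and the five-membered nickelacycle is only transient. Syn addition across the alkyne places C15 cis to C6, so C4=C5 can only be E within the ring; at C6 the oxygen must lie in the C4=C5 plane next to nickel, and in the crown-like array with the trans-lactone diequatorial this in-plane site is the ring face opposite to H7, so C7/C8 should impose the 6S alkoxide, which step 17 inverts. The selectivities needed are endo regiochemistry (unhindered terminal carbon plus a small NHC), no enoate–alkyne coupling (C11=C13 is masked as the Mannich base), no reductive pathway (4 has no β-hydrogen) and cyclisation over oligomerisation (slow addition at high dilution).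

Step 17
Reactants: 26 (3R,6S,7S,8S,11S)-3-(tert-butyldimethylsilyloxy)-13-(dimethylamino)-6-hydroxy-15-(3-methylbutanoyloxy)germacra-1(10)E,4E-dien-12,8-olide
Product: 27 (3R,6R,7R,8S,11S)-3-(tert-butyldimethylsilyloxy)-13-(dimethylamino)-6,15-bis(3-methylbutanoyloxy)germacra-1(10)E,4E-dien-12,8-olide
Conditions: 3-methylbutanoic acid, PPh3, DIAD, toluene, 0 °C to rt
Reagents that add atoms: 3-methylbutanoic acid, CC(C)CC(=O)O
Why: Mitsunobu esterification displaces the activated C6 oxygen by SN2 with inversion (6S to 6R), helped by the C6–O bond lying in the nodal plane of the C4=C5 π bond (ionisation and SN2′ disfavoured) and by a backside that points to the open ring periphery.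

Step 18
Reactants: 27 (3R,6R,7R,8S,11S)-3-(tert-butyldimethylsilyloxy)-13-(dimethylamino)-6,15-bis(3-methylbutanoyloxy)germacra-1(10)E,4E-dien-12,8-olide
Product: 29 (3R,6R,7R,8S)-3-(tert-butyldimethylsilyloxy)-6,15-bis(3-methylbutanoyloxy)germacra-1(10)E,4E,11(13)-trien-12,8-olide, via trimethylammonium iodide 28 (not isolated)
Conditions: MeI, THF, rt; then aq. NaHCO3, CH2Cl2, rt
Reagents that add atoms: none
Why: Quaternisation of the Mannich base followed by mild-base E1cB (Hofmann-type) elimination is the standard release of an α-methylene-γ-lactone and leaves the two esters and the silyl ether untouched.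

Step 19
Reactants: 29 (3R,6R,7R,8S)-3-(tert-butyldimethylsilyloxy)-6,15-bis(3-methylbutanoyloxy)germacra-1(10)E,4E,11(13)-trien-12,8-olide
Product: 30 (3R,6R,7R,8S)-3-hydroxy-6,15-bis(3-methylbutanoyloxy)germacra-1(10)E,4E,11(13)-trien-12,8-olide (target)
Conditions: HF·pyridine, pyridine, THF, 0 °C to rt
Reagents that add atoms: none
Why: Fluoride-mediated desilylation in a slightly acidic medium frees C3–OH without the base-induced O15 to O3 acyl shift or conjugate addition to the methylene lactone.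

**Compound list**
1 | 3-methylbutanoyl chloride | CC(C)CC(=O)Cl | starting material
2 | chloromethyl 3-methylbutanoate | CC(C)CC(=O)OCCl | intermediate
3 | iodomethyl 3-methylbutanoate | CC(C)CC(=O)OCI | intermediate
4 | [(3-methylbutanoyloxy)methyl]zinc iodide | CC(C)CC(=O)OC[Zn]I | intermediate
5 | tert-butyldimethyl(pent-4-yn-1-yloxy)silane | C#CCCCO[Si](C)(C)C(C)(C)C | starting material
6 | (E)-alkenyldimethylalane from 5 (CH3 and Al cis) | C[Al](C)/C=C(\C)CCCO[Si](C)(C)C(C)(C)C | intermediate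
7 | lithium butyl(alkenyl)dimethylalanate from 6 | [Li+].CCCC[Al-](C)(C)/C=C(\C)CCCO[Si](C)(C)C(C)(C)C | intermediate
8 | (3E)-7-(tert-butyldimethylsilyloxy)-4-methylhept-3-en-1-ol | OCC/C=C(\C)CCCO[Si](C)(C)C(C)(C)C | intermediate
9 | (3E)-7-(tert-butyldimethylsilyloxy)-4-methylhept-3-enal | O=CC/C=C(\C)CCCO[Si](C)(C)C(C)(C)C | intermediate
10 | (3R,5E)-9-(tert-butyldimethylsilyloxy)-6-methyl-1-(trimethylsilyl)non-5-en-1-yn-3-ol | CC(C)(C)[Si](C)(C)OCCC/C(C)=C/C[C@@H](O)C#C[Si](C)(C)C | intermediate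
11 | (3R,5E)-3,9-bis(tert-butyldimethylsilyloxy)-6-methyl-1-(trimethylsilyl)non-5-en-1-yne | CC(C)(C)[Si](C)(C)OCCC/C(C)=C/C[C@@H](O[Si](C)(C)C(C)(C)C)C#C[Si](C)(C)C | intermediate
12 | (4E,7R)-7-(tert-butyldimethylsilyloxy)-4-methyl-9-(trimethylsilyl)non-4-en-8-yn-1-ol | OCCC/C(C)=C/C[C@@H](O[Si](C)(C)C(C)(C)C)C#C[Si](C)(C)C | intermediate
13 | (4E,7R)-7-(tert-butyldimethylsilyloxy)-4-methyl-9-(trimethylsilyl)non-4-en-8-ynal | O=CCC/C(C)=C/C[C@@H](O[Si](C)(C)C(C)(C)C)C#C[Si](C)(C)C | intermediate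
14 | (2S,4E,7R)-2-(anilinooxy)-7-(tert-butyldimethylsilyloxy)-4-methyl-9-(trimethylsilyl)non-4-en-8-ynal | O=C[C@@H](ONc1ccccc1)C/C(C)=C/C[C@@H](O[Si](C)(C)C(C)(C)C)C#C[Si](C)(C)C | intermediate
15 | ethyl (2Z,4S,6E,9R)-4-(anilinooxy)-9-(tert-butyldimethylsilyloxy)-6-methyl-11-(trimethylsilyl)undeca-2,6-dien-10-ynoate | CCOC(=O)/C=C\[C@@H](ONc1ccccc1)C/C(C)=C/C[C@@H](O[Si](C)(C)C(C)(C)C)C#C[Si](C)(C)C | intermediate
16 | ethyl (2Z,4S,6E,9R)-9-(tert-butyldimethylsilyloxy)-4-hydroxy-6-methyl-11-(trimethylsilyl)undeca-2,6-dien-10-ynoate | CCOC(=O)/C=C\[C@@H](O)C/C(C)=C/C[C@@H](O[Si](C)(C)C(C)(C)C)C#C[Si](C)(C)C | intermediate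
17 | (5S)-5-[(2E,5R)-5-(tert-butyldimethylsilyloxy)-2-methyl-7-(trimethylsilyl)hept-2-en-6-yn-1-yl]furan-2(5H)-one | O=C1O[C@@H](C/C(C)=C/C[C@@H](O[Si](C)(C)C(C)(C)C)C#C[Si](C)(C)C)C=C1 | intermediate
18 | (4R,5S)-4-(1,3-dioxolan-2-yl)-5-[(2E,5R)-5-(tert-butyldimethylsilyloxy)-2-methyl-7-(trimethylsilyl)hept-2-en-6-yn-1-yl]oxolan-2-one (4,5-trans) | O=C1C[C@@H](C2OCCO2)[C@H](C/C(C)=C/C[C@@H](O[Si](C)(C)C(C)(C)C)C#C[Si](C)(C)C)O1 | intermediate
19 | lithium enolate of 18 | [Li]OC1=C[C@@H](C2OCCO2)[C@H](C/C(C)=C/C[C@@H](O[Si](C)(C)C(C)(C)C)C#C[Si](C)(C)C)O1 | intermediate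
20 | (3S,4R,5S)-3-[(dimethylamino)methyl]-4-(1,3-dioxolan-2-yl)-5-[(2E,5R)-5-(tert-butyldimethylsilyloxy)-2-methyl-7-(trimethylsilyl)hept-2-en-6-yn-1-yl]oxolan-2-one (3,4-trans, 4,5-trans) | O=C1[C@H](CN(C)C)[C@@H](C2OCCO2)[C@H](C/C(C)=C/C[C@@H](O[Si](C)(C)C(C)(C)C)C#C[Si](C)(C)C)O1 | intermediate
21 | (3S,4R,5S)-3-[(dimethylamino)methyl]-4-(1,3-dioxolan-2-yl)-5-[(2E,5R)-5-(tert-butyldimethylsilyloxy)-2-methylhept-2-en-6-yn-1-yl]oxolan-2-one | O=C1[C@H](CN(C)C)[C@@H](C2OCCO2)[C@H](C/C(C)=C/C[C@@H](O[Si](C)(C)C(C)(C)C)C#C)O1 | intermediate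
22 | 2,6-lutidinium mixed acetal triflate from 21 (C6 bears OCH2CH2OSiEt3 and N-lutidinium; C6 unassigned) | O=C1[C@H](CN(C)C)[C@@H](C(OCCO[Si](CC)(CC)CC)[n+]2c(C)cccc2C)[C@H](C/C(C)=C/C[C@@H](O[Si](C)(C)C(C)(C)C)C#C)O1.[O-]S(=O)(=O)C(F)(F)F | intermediate
23 | (2S,3R,4S)-2-[(2E,5R)-5-(tert-butyldimethylsilyloxy)-2-methylhept-2-en-6-yn-1-yl]-4-[(dimethylamino)methyl]-5-oxooxolane-3-carbaldehyde | O=C1[C@H](CN(C)C)[C@@H](C=O)[C@H](C/C(C)=C/C[C@@H](O[Si](C)(C)C(C)(C)C)C#C)O1 | intermediate
24 | oxanickelacyclopentene (Ni on C4 and O6, ligands omitted) | CN(C)C[C@H]1C(=O)O[C@H]2C/C(C)=C/C[C@@H](O[Si](C)(C)C(C)(C)C)/C3=C/[C@H](O[Ni]3)[C@H]12 | intermediate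
25 | iodozinc alkoxide of 26 | CN(C)C[C@H]1C(=O)O[C@H]2C/C(C)=C/C[C@@H](O[Si](C)(C)C(C)(C)C)/C(COC(=O)CC(C)C)=C/[C@H](O[Zn]I)[C@H]12 | intermediate
26 | (3R,6S,7S,8S,11S)-3-(tert-butyldimethylsilyloxy)-13-(dimethylamino)-6-hydroxy-15-(3-methylbutanoyloxy)germacra-1(10)E,4E-dien-12,8-olide (OH on the ring face opposite to H7; H7/H8 anti) | CN(C)C[C@H]1C(=O)O[C@H]2C/C(C)=C/C[C@@H](O[Si](C)(C)C(C)(C)C)/C(COC(=O)CC(C)C)=C/[C@H](O)[C@H]12 | intermediate
27 | (3R,6R,7R,8S,11S)-3-(tert-butyldimethylsilyloxy)-13-(dimethylamino)-6,15-bis(3-methylbutanoyloxy)germacra-1(10)E,4E-dien-12,8-olide | CN(C)C[C@H]1C(=O)O[C@H]2C/C(C)=C/C[C@@H](O[Si](C)(C)C(C)(C)C)/C(COC(=O)CC(C)C)=C/[C@@H](OC(=O)CC(C)C)[C@H]12 | intermediate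
28 | 13-trimethylammonium iodide of 27 | C[N+](C)(C)C[C@H]1C(=O)O[C@H]2C/C(C)=C/C[C@@H](O[Si](C)(C)C(C)(C)C)/C(COC(=O)CC(C)C)=C/[C@@H](OC(=O)CC(C)C)[C@H]12.[I-] | intermediate
29 | (3R,6R,7R,8S)-3-(tert-butyldimethylsilyloxy)-6,15-bis(3-methylbutanoyloxy)germacra-1(10)E,4E,11(13)-trien-12,8-olide | C=C1C(=O)O[C@H]2C/C(C)=C/C[C@@H](O[Si](C)(C)C(C)(C)C)/C(COC(=O)CC(C)C)=C/[C@@H](OC(=O)CC(C)C)[C@H]12 | intermediate
30 | (3R,6R,7R,8S)-3-hydroxy-6,15-bis(3-methylbutanoyloxy)germacra-1(10)E,4E,11(13)-trien-12,8-olide | C=C1C(=O)O[C@H]2C/C(C)=C/C[C@@H](O)/C(COC(=O)CC(C)C)=C/[C@@H](OC(=O)CC(C)C)[C@H]12 | target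

**Step count**
Total step count: 19. Longest linear sequence: 16 steps (5 to 30, steps 4–19). Steps 1–3 form a three-step side branch.

**Steps most likely to fail**

1. Step 16 (proposed new method). The following may go wrong:
   - Intermolecular coupling or exo-mode closure may outrun formation of the strained ten-membered ring.
   - Transfer of the acyloxymethyl group from zinc to nickel may be too slow.
   - The facial selectivity at C6 may be poor or reversed.

   The fallback sets out from 21, comes back at 26 (or at 27), and uses known chemistry only: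
   - Rhodium-catalysed silylformylation of 21 (Me2PhSiH, CO, Rh4(CO)12 cat., toluene) forms C4–C15 from CO, with silicon added syn on C5, and gives the (Z)-β-silyl enal F1.
   - Luche reduction gives the allylic alcohol F2.
   - 3-Methylbutanoic anhydride/DMAP gives the ester F3.
   - Stereoretentive iododesilylation (NIS, HFIP, amine kept protonated with TFA) gives the vinyl iodide F4.
   - TESOTf/2,6-lutidine, then water, gives the iodo aldehyde F5.
   - A Nozaki–Hiyama–Kishi macrocyclisation (CrCl2, NiCl2 cat., DMF–THF, high dilution) closes C5–C6 to 26.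
   - Any 6R alcohol F6 formed there (or in step 16 itself) is acylated with retention by 3-methylbutanoic anhydride/DMAP and joins the route at 27.

2. Step 17. The following may go wrong:
   - Elimination toward a C6=C7 diene may compete.
   - Displacement of the hindered oxyphosphonium ion by a weakly acidic aliphatic acid may be sluggish.
   - A prior O15 to O6 acyl shift may block the inversion.

   The fallback sets out from 26 and comes back at 27. It replaces the redox condensation by a discrete leaving group and a naked carboxylate. ClCH2SO2Cl/pyridine at 0 °C gives the 6S chloromethanesulfonate F7. This is displaced by caesium 3-methylbutanoate/18-crown-6 in toluene by SN2 with inversion.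

3. Step 6. Enolisation of the β,γ-unsaturated aldehyde, with migration of the double bond into conjugation, or insufficient enantiofacial control may occur. The fallback sets out from 9 and comes back at 10:
   - LiC≡CSiMe3 in THF at −78 °C gives the racemic propargylic alcohol F8.
   - Dess–Martin oxidation gives the ynone F9.
   - Noyori asymmetric transfer hydrogenation with the (R,R)-TsDPEN–Ru(p-cymene) catalyst in i-PrOH sets C3 as R under catalyst control.

Further compounds
F1 | step 16 | (Z)-β-(dimethylphenylsilyl) enal from 21 (CHO on C4, Si on C5, cis) | O=C1[C@H](CN(C)C)[C@@H](C2OCCO2)[C@H](C/C(C)=C/C[C@@H](O[Si](C)(C)C(C)(C)C)/C(C=O)=C/[Si](C)(C)c2ccccc2)O1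
F2 | step 16 | C15 allylic alcohol from F1 | O=C1[C@H](CN(C)C)[C@@H](C2OCCO2)[C@H](C/C(C)=C/C[C@@H](O[Si](C)(C)C(C)(C)C)/C(CO)=C/[Si](C)(C)c2ccccc2)O1
F3 | step 16 | C15 3-methylbutanoate of F2 | O=C1[C@H](CN(C)C)[C@@H](C2OCCO2)[C@H](C/C(C)=C/C[C@@H](O[Si](C)(C)C(C)(C)C)/C(COC(=O)CC(C)C)=C/[Si](C)(C)c2ccccc2)O1
F4 | step 16 | C5 vinyl iodide (I cis to C15) | O=C1[C@H](CN(C)C)[C@@H](C2OCCO2)[C@H](C/C(C)=C/C[C@@H](O[Si](C)(C)C(C)(C)C)/C(COC(=O)CC(C)C)=C/I)O1
F5 | step 16 | iodo aldehyde from F4 | O=C1[C@H](CN(C)C)[C@@H](C=O)[C@H](C/C(C)=C/C[C@@H](O[Si](C)(C)C(C)(C)C)/C(COC(=O)CC(C)C)=C/I)O1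
F6 | step 16 | (3R,6R,7S,8S,11S) alcohol, the C6 epimer of 26 | CN(C)C[C@H]1C(=O)O[C@H]2C/C(C)=C/C[C@@H](O[Si](C)(C)C(C)(C)C)/C(COC(=O)CC(C)C)=C/[C@@H](O)[C@H]12
F7 | step 17 | 6S chloromethanesulfonate of 26 | CN(C)C[C@H]1C(=O)O[C@H]2C/C(C)=C/C[C@@H](O[Si](C)(C)C(C)(C)C)/C(COC(=O)CC(C)C)=C/[C@H](OS(=O)(=O)CCl)[C@H]12
F8 | step 6 | racemic (5E)-9-(tert-butyldimethylsilyloxy)-6-methyl-1-(trimethylsilyl)non-5-en-1-yn-3-ol | CC(C)(C)[Si](C)(C)OCCC/C(C)=C/CC(O)C#C[Si](C)(C)C
F9 | step 6 | (5E)-9-(tert-butyldimethylsilyloxy)-6-methyl-1-(trimethylsilyl)non-5-en-1-yn-3-one | CC(C)(C)[Si](C)(C)OCCC/C(C)=C/CC(=O)C#C[Si](C)(C)C
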